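The tetrahydropyran ring B of the 6,8-dioxabicyclo[3.2.1]octane (bridging oxygen, ketal carbon, ring-fusion CH, pyranone-bearing CH, CH2, O–CH) is read as a masked 2H-pyran: oxygen, ketal carbon and ring-fusion CH are the O=C–CH unit of a cyclohexane-1,3-dione, the other three carbons an enal. A Knoevenagel/6π-oxa-electrocyclisation (formal oxa-[3+3]) between an (R)-4-silyloxy-1,3-dione and an (S)-4-silyloxy-2-enal makes the C–C bond at the ring-fusion carbon and the ring C–O bond in one operation; the closure is reversible, so the unwanted C2 epimer is returned through the open triene to the wanted one. Desilylative ketalisation then gives a tricyclic ketal enone, and conjugate addition of 4-hydroxy-6-methyl-2-pyrone with hemiketalisation completes the target.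

Key step: step 8

Assumption (chemistry): the lipase of step 2 is taken to show the usual preference of this enzyme class for the (R)-configured secondary acetate (sp2 carbonyl side as the larger substituent); if the sense proved opposite, the recovered acetate would be methanolysed and carried on instead.

**Step 1**
Reactants: 1 3-ethoxycyclohex-2-en-1-one
Product: 2 (±)-6-acetoxy-3-ethoxycyclohex-2-en-1-one (racemic)
Conditions: Mn(OAc)3·2H2O (2.5 equiv), benzene, reflux, azeotropic removal of water
Reagents that add atoms: manganese triacetate, CC(=O)[O-].CC(=O)[O-].CC(=O)[O-].[Mn+3]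
Why: Mn(OAc)3-mediated α'-acetoxylation of an enone, in which the manganese enolate formed on the CH2 side of the ketone (C6) is oxidised and captures acetate while the vinylogous ester blocks the other side, gives the racemic α'-acetoxy ketone.

**Step 2**
Reactants: 2 (±)-6-acetoxy-3-ethoxycyclohex-2-en-1-one
Product: 3 (R)-3-ethoxy-6-hydroxycyclohex-2-en-1-one
Conditions: Burkholderia cepacia lipase (Amano PS), phosphate buffer pH 7/MTBE, 25 °C, run to about half conversion
Reagents that add atoms: none
Why: Lipase-catalysed (serine hydrolase) kinetic resolution by enantioselective hydrolysis of a cyclic secondary acetate, which is expected to cleave the (R)-acetate and leave the (S)-acetate for chromatographic removal, sets the carbinol stereocentre that becomes the CH–OH next to the hemiketal carbon of the target.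

**Step 3**
Reactants: 3 (R)-3-ethoxy-6-hydroxycyclohex-2-en-1-one
Product: 4 (R)-6-(tert-butyldimethylsilyloxy)-3-ethoxycyclohex-2-en-1-one
Conditions: TBSCl, imidazole, DMF, 0 °C to rt
Reagents that add atoms: tert-butyldimethylsilyl chloride, CC(C)(C)[Si](C)(C)Cl
Why: Standard silylation of a secondary alcohol with TBSCl and imidazole, which touches no bond at the stereocentre.

**Step 4**
Reactants: 4 (R)-6-(tert-butyldimethylsilyloxy)-3-ethoxycyclohex-2-en-1-one
Product: 5 (R)-4-(tert-butyldimethylsilyloxy)cyclohexane-1,3-dione
Conditions: 1 M aq. HCl, THF, 0 °C to rt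
Reagents that add atoms: water, O
Why: Acid-catalysed hydrolysis of the vinylogous ester (an enol ether) releases the 1,3-dione, the secondary TBS ether surviving cold dilute acid and the silyloxy-bearing centre not being epimerised under these non-basic conditions.

**Step 5**
Reactants: 6 (S)-1,2-epoxyoctane
Product: 7 (S)-non-1-en-3-ol
Conditions: Me3S+ I− (3 equiv), n-BuLi (3 equiv), THF, −10 °C to rt
Reagents that add atoms: trimethylsulfonium iodide, C[S+](C)C.[I-]
Why: One-carbon homologation of a terminal epoxide to an allylic alcohol with dimethylsulfonium methylide (epoxide opening at the CH2 terminus, then ylide-mediated elimination of dimethyl sulfide from the sulfonium alkoxide) leaves the carbinol carbon untouched, so the (S) configuration of the future hexyl-bearing O–CH is taken over from 6.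

**Step 6**
Reactants: 7 (S)-non-1-en-3-ol
Product: 8 (S)-tert-butyldimethyl(non-1-en-3-yloxy)silane
Conditions: TBSCl, imidazole, DMF, rt
Reagents that add atoms: tert-butyldimethylsilyl chloride, CC(C)(C)[Si](C)(C)Cl
Why: Standard silylation of a secondary allylic alcohol, with no change at the stereocentre.

**Step 7**
Reactants: 8 (S)-tert-butyldimethyl(non-1-en-3-yloxy)silane; 9 (E)-but-2-enal (crotonaldehyde, 5 equiv)
Product: 10 (S,E)-4-(tert-butyldimethylsilyloxy)dec-2-enal
Conditions: second-generation Hoveyda–Grubbs catalyst, RuCl2(H2IMes)(=CH–C6H4-2-OiPr) (3 mol %), CH2Cl2, 40 °C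
Reagents that add atoms: none
Why: Olefin cross-metathesis of the terminal alkene with excess crotonaldehyde exchanges the CH2 terminus for CH–CHO with loss of propene and gives the conjugated (E)-enal as the thermodynamic isomer without touching the allylic stereocentre.

**Step 8**
Reactants: 5 (R)-4-(tert-butyldimethylsilyloxy)cyclohexane-1,3-dione; 10 (S,E)-4-(tert-butyldimethylsilyloxy)dec-2-enal
Product: 13 (2S,6R)-6-(tert-butyldimethylsilyloxy)-2-[(1S)-1-(tert-butyldimethylsilyloxy)heptyl]-7,8-dihydro-2H-chromen-5(6H)-one, via oxatriene 11 (not isolated), via C2 epimer 12 (not isolated)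
Conditions: ethylenediammonium diacetate (EDDA, 20 mol %), toluene, 50 °C; fraction holding 12 returned to toluene, 80 °C
Reagents that add atoms: none
Why: EDDA condenses the enal, through its iminium ion, with C2 of the dione (Knoevenagel condensation) to give the 1-oxatriene 11, which closes by thermal 6π-oxa-electrocyclisation; the closest known reaction type is the formal oxa-[3+3] annulation of cyclic 1,3-diones with α,β-unsaturated aldehydes. The one ring formed, the 2H-pyran that becomes ring B, closes in the disrotatory 6π mode, the carbonyl oxygen bonding to the enal β-carbon. The one new stereocentre, C2 of the pyran, is set in this reversible closure under only weak bias from the neighbouring silyloxy carbon, so the (2R)-epimer 12 forms beside 13; 13 is drawn off by chromatography and the fraction that holds 12 goes back without purification into toluene at 80 °C, where 12 reopens to 11 and recloses, so that the material should converge on 13. The two silyloxy stereocentres come unchanged from 5 and 10. Regioselectivity between the two carbonyl oxygens is needed and rests on thermodynamic control through 11: closure by the oxygen remote from the OTBS group leaves the push-pull carbonyl beside the inductively withdrawing silyloxy carbon, the better acceptor, and any regioisomer re-enters the same equilibrium. Condensation at the aldehyde carbon rather than conjugate addition is secured by the branched γ-silyloxy carbon that shields the β-position, and the acidic dione keeps the medium buffered so that the iminium ion is consumed before γ-deprotonation can erode the (S) centre.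

**Step 9**
Reactants: 13 (2S,6R)-6-(tert-butyldimethylsilyloxy)-2-[(1S)-1-(tert-butyldimethylsilyloxy)heptyl]-7,8-dihydro-2H-chromen-5(6H)-one
Product: 15 (1R,4R,9S,10S)-10-hexyl-4-hydroxy-11,12-dioxatricyclo[7.2.1.0^1,6]dodec-6-en-5-one, via diol 14 (not isolated)
Conditions: HF·pyridine, pyridine, THF, 0 °C to rt; then CSA (10 mol %), CH2Cl2, 0 °C to rt
Reagents that add atoms: none
Why: Fluoride cleaves both silyl ethers and, under CSA at room temperature, the dienol ether of diol 14 is protonated at C3 and the side-chain hydroxyl captures the resulting oxocarbenium carbon C8a to close the dioxolane (the acid-catalysed intramolecular ketalisation of a hydroxy-substituted 3-alkoxy-enone that leads to 6,8-dioxabicyclo[3.2.1]octanes), which leaves the double bond conjugated with the ketone, carries the retained (2S,1'S) carbinol centres into the exo-hexyl bicycle, fixes the ketal carbon through the bridge and, because no ring opening occurs at this temperature, preserves C2 and the regiochemistry.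

**Step 10**
Reactants: 15 (1R,4R,9S,10S)-10-hexyl-4-hydroxy-11,12-dioxatricyclo[7.2.1.0^1,6]dodec-6-en-5-one; 16 4-hydroxy-6-methyl-2H-pyran-2-one (1.5 equiv)
Product: 18 Trichopsistide B, via keto tautomer 17 (not isolated)
Conditions: Et3N (0.3 equiv), MeCN, 40 °C
Reagents that add atoms: none
Why: Amine-catalysed Michael addition of C3 of the hydroxypyranone to the s-cis enone takes place on the face of ring B opposite to the dioxolane bridge, whose two atoms are syn-axial to the other face, and so sets the pyranone-bearing CH, after which keto tautomer 17 equilibrates by enolisation and 6-exo-trig hemiketalisation to the thermodynamic ring-chain tautomer, in which the ring-fusion hydrogen is cis to the new C–H (the ring B CH2 then stands pseudoaxial on the new dihydropyran, clear of the lactone carbonyl) and the hemiketal hydroxyl is axial (anomeric effect).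

**Compound list**

1 | 3-ethoxycyclohex-2-en-1-one | CCOC1=CC(=O)CCC1 | starting material
2 | (±)-6-acetoxy-3-ethoxycyclohex-2-en-1-one (racemic) | CCOC1=CC(=O)C(OC(C)=O)CC1 | intermediate
3 | (R)-3-ethoxy-6-hydroxycyclohex-2-en-1-one | CCOC1=CC(=O)[C@H](O)CC1 | intermediate
4 | (R)-6-(tert-butyldimethylsilyloxy)-3-ethoxycyclohex-2-en-1-one | CCOC1=CC(=O)[C@H](O[Si](C)(C)C(C)(C)C)CC1 | intermediate
5 | (R)-4-(tert-butyldimethylsilyloxy)cyclohexane-1,3-dione | O=C1CC(=O)[C@H](O[Si](C)(C)C(C)(C)C)CC1 | intermediate
6 | (S)-1,2-epoxyoctane ((S)-2-hexyloxirane) | CCCCCC[C@H]1CO1 | starting material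
7 | (S)-non-1-en-3-ol | CCCCCC[C@H](O)C=C | intermediate
8 | (S)-tert-butyldimethyl(non-1-en-3-yloxy)silane | CCCCCC[C@H](O[Si](C)(C)C(C)(C)C)C=C | intermediate
9 | (E)-but-2-enal (crotonaldehyde) | C/C=C/C=O | starting material
10 | (S,E)-4-(tert-butyldimethylsilyloxy)dec-2-enal | CCCCCC[C@H](O[Si](C)(C)C(C)(C)C)/C=C/C=O | intermediate
11 | (R)-4-(tert-butyldimethylsilyloxy)-2-[(2E,4S)-4-(tert-butyldimethylsilyloxy)dec-2-en-1-ylidene]cyclohexane-1,3-dione (oxatriene, C1 carbonyl cis to the diene) | CCCCCC[C@H](O[Si](C)(C)C(C)(C)C)/C=C/C=C1\C(=O)CC[C@@H](O[Si](C)(C)C(C)(C)C)C1=O | intermediate (not isolated)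
12 | (2R,6R)-6-(tert-butyldimethylsilyloxy)-2-[(1S)-1-(tert-butyldimethylsilyloxy)heptyl]-7,8-dihydro-2H-chromen-5(6H)-one (C2 epimer of 13) | CCCCCC[C@H](O[Si](C)(C)C(C)(C)C)[C@H]1C=CC2=C(O1)CC[C@@H](O[Si](C)(C)C(C)(C)C)C2=O | intermediate (not isolated)
13 | (2S,6R)-6-(tert-butyldimethylsilyloxy)-2-[(1S)-1-(tert-butyldimethylsilyloxy)heptyl]-7,8-dihydro-2H-chromen-5(6H)-one | CCCCCC[C@H](O[Si](C)(C)C(C)(C)C)[C@@H]1C=CC2=C(O1)CC[C@@H](O[Si](C)(C)C(C)(C)C)C2=O | intermediate
14 | (2S,6R)-6-hydroxy-2-[(1S)-1-hydroxyheptyl]-7,8-dihydro-2H-chromen-5(6H)-one | CCCCCC[C@H](O)[C@@H]1C=CC2=C(O1)CC[C@@H](O)C2=O | intermediate (not isolated)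
15 | (1R,4R,9S,10S)-10-hexyl-4-hydroxy-11,12-dioxatricyclo[7.2.1.0^1,6]dodec-6-en-5-one | CCCCCC[C@@H]1O[C@]23CC[C@@H](O)C(=O)C3=CC[C@@H]1O2 | intermediate
16 | 4-hydroxy-6-methyl-2H-pyran-2-one | Cc1cc(O)cc(=O)o1 | starting material
17 | (1R,4R,6S,7R,9S,10S)-10-hexyl-4-hydroxy-7-(4-hydroxy-6-methyl-2-oxo-2H-pyran-3-yl)-11,12-dioxatricyclo[7.2.1.0^1,6]dodecan-5-one (keto tautomer of 18) | CCCCCC[C@@H]1O[C@]23CC[C@@H](O)C(=O)[C@@H]3[C@@H](C[C@@H]1O2)c4c(O)cc(C)oc4=O | intermediate (not isolated)
18 | Trichopsistide B | CCCCCC[C@@H]1O[C@]23CC[C@@H](O)[C@@]4(O)Oc5cc(C)oc(=O)c5[C@H](C[C@@H]1O2)[C@H]34 | target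

**Step count and risks**

Total step count: 10. Longest linear sequence: 7 steps (steps 1, 2, 3, 4, 8, 9, 10).

The three steps most likely to fail:

Step 8. The thermal return of the C2 epimer may be eroded by a 1,7-hydrogen shift in the open triene, the ring closure may partition between the two carbonyl oxygens, γ-deprotonation of the iminium ion may erode the side-chain configuration, and conjugate addition may compete with condensation. The fallback moves the C6 oxygenation behind the annulation. It sets out from 10 and commercial cyclohexane-1,3-dione (O=C1CCCC(=O)C1), which is symmetrical, so that only one regioisomer can form. The same EDDA annulation gives (2S)-2-[(1S)-1-(tert-butyldimethylsilyloxy)heptyl]-7,8-dihydro-2H-chromen-5(6H)-one F1 together with its (2R)-epimer F2, which goes back through the same thermal ring-opening equilibrium as in the main route. Kinetic deprotonation of F1 at C6, the only α'-position of the vinylogous ester (LiN(iPr)2, THF, −78 °C), and oxidation of the enolate with enantiopure (camphorsulfonyl)oxaziridine give (2S,6R)-6-hydroxy-2-[(1S)-1-(tert-butyldimethylsilyloxy)heptyl]-7,8-dihydro-2H-chromen-5(6H)-one F3. The enantiomer of the oxidant is chosen on the model ketone 1 for the (6R) sense, and the minor C6 epimer is removed. F3 enters step 9, where fluoride converts it into 14, so the fallback comes back to the route at 14.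

Step 9. The hydroxyl may add to the other terminus of the allyl oxocarbenium ion (C4), giving a bridged ether that keeps the vinylogous ester, or the ketal may stay in an unfavourable equilibrium with the pyran. The fallback does not isolate the ketal enone but draws it out of the equilibrium. It sets out from 14 (from 13 by the fluoride stage alone), which is warmed with 16 and an Et3N/AcOH buffer in MeCN at 60 °C. Every molecule that reaches 15 is then captured by conjugate addition and locked as the hemiketal, and the fallback comes back to the route at 18. It makes no compound outside the list.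

Step 10. Under amine catalysis, β-elimination of the ketal oxygen after γ-deprotonation, or epimerisation of the hydroxy ketone, may outrun a sluggish conjugate addition, and O-alkylation of the pyranone may compete. The fallback is a base-free Mukaiyama–Michael addition. It sets out from 15 and 16: 16 is silylated with HMDS to 6-methyl-4-(trimethylsilyloxy)-2H-pyran-2-one F4, which adds to 15 under Sc(OTf)3 (5 mol %) in CH2Cl2 at −20 °C with the same facial bias. Work-up with aqueous citric acid cleaves the silyl groups and gives 17, which closes to the hemiketal, so the fallback comes back to the route at 18.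

**Further compounds**

F1 | step 8 | (2S)-2-[(1S)-1-(tert-butyldimethylsilyloxy)heptyl]-7,8-dihydro-2H-chromen-5(6H)-one | CCCCCC[C@H](O[Si](C)(C)C(C)(C)C)[C@@H]1C=CC2=C(O1)CCCC2=O
F2 | step 8 | (2R)-2-[(1S)-1-(tert-butyldimethylsilyloxy)heptyl]-7,8-dihydro-2H-chromen-5(6H)-one | CCCCCC[C@H](O[Si](C)(C)C(C)(C)C)[C@H]1C=CC2=C(O1)CCCC2=O
F3 | step 8 | (2S,6R)-6-hydroxy-2-[(1S)-1-(tert-butyldimethylsilyloxy)heptyl]-7,8-dihydro-2H-chromen-5(6H)-one | CCCCCC[C@H](O[Si](C)(C)C(C)(C)C)[C@@H]1C=CC2=C(O1)CC[C@@H](O)C2=O
F0 | step 9 | none | none
F4 | step 10 | 6-methyl-4-(trimethylsilyloxy)-2H-pyran-2-one | Cc1cc(O[Si](C)(C)C)cc(=O)o1
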